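All runs are calculated on assumed constants, noise included.

I start from a leftover: at 120 min the dawn run reads 41.9% product, so 58.1% of the substrate charged is still in some other form.

| flask | substrate | coupling partner | catalyst | temperature | remark | time |
|---|---|---|---|---|---|---|
| dusk | 20 mM | 0.45 equiv | 0.1 mol% | 20 °C | run made earlier |  |
| dawn | 20 mM | 3.6 equiv | 0.1 mol% | 35 °C | run made earlier |  |
| violet | 20 mM | 2.80 equiv | 0.1 mol% | 35 °C |  | 2.5 h |
| blue | 20 mM | 0.950 equiv | 0.1 mol% | 35 °C |  | 2.5 h |
| green | 20 mM | 1.40 equiv | 0.1 mol% | 35 °C |  | 2.5 h |
| teal | 20 mM | 0.310 equiv | 0.1 mol% | 35 °C |  | 2.5 h |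
| amber | 20 mM | 0.470 equiv | 0.1 mol% | 35 °C |  | 2.5 h |
| ochre | 20 mM | 0.640 equiv | 0.1 mol% | 35 °C |  | 2.5 h |

dusk run (percent of the substrate charged): time / h: product / % = 0.500: 0.9; 1.00: 1.4; 2.00: 3.4; 3.00: 4.1; 4.00: 5.5

dawn run (percent of the substrate charged): time / min: product / % = 15.0: 5.4; 30.0: 12.3; 50.0: 20.1; 60.0: 24.3; 80.0: 30.9; 90.0: 34.1; 120: 41.9

(readings scatter by 0.3 percentage points)

- for product the crystals and idle adduct are counted in
- as a solid, counted per litre of solution: crystals
- what was read earlier has a scatter of 0.3 percentage points, one standard deviation
- steps that have been proposed: substrate + catalyst -> catalyst + intermediate; coupling partner + catalyst + intermediate -> catalyst + product; crystals <-> product; coupling partner + product <-> idle adduct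

1. all flasks from highest to lowest amount of product, in percent of the substrate charged, at 2.5 h (violet / blue / green / teal / amber / ochre)
2. the amount of product, in percent of the substrate charged of the flask you put first, at 2.5 h
3. the amount of product, in percent of the substrate charged of the flask you put last, at 2.5 h

Minus the natural logarithm of that leftover fraction, divided by the time, gives a pseudo-first-order constant read off the dawn run, 0.272 h⁻¹. The reading at 30.0 min gives 0.262 h⁻¹, so I use one constant for the whole dawn run.

But does that constant follow the coupling partner? The dusk run gives 0.0141 h⁻¹, so dawn is 19.3 times faster with 8.00 times the partner. If the constant is proportional to the partner, that leaves a factor of 2.40 for the warmer bath, a plausible size, so I assume that proportion, scale the constant with equivalents and hold the partner as charged.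

My reckoning then gives violet 41.0% and teal 5.68%.

The forecast is violet > green > blue > ochre > amber > teal, with 40% on top and 5.5% at the bottom: “Product therefore ranks with partner charge.” Its teal figure is lower than mine.

The flasks give violet > green > blue > ochre > amber > teal, with violet at 40.8% and teal at 5.70%.

    substrate + catalyst → catalyst + intermediate (k = 7.20 × 10⁵ M⁻¹ h⁻¹, Ea = 39.0 kJ mol⁻¹)
    coupling partner + catalyst + intermediate → catalyst + product (k = 2.20 × 10⁵ M⁻² h⁻¹, Ea = 43.0 kJ mol⁻¹)
    crystals ⇌ product, rate k3*(cs3 - [product]) while solid is left; crystals form when [product] > cs3 (solubility = 1.40 mM, k = 82.0 h⁻¹)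
    coupling partner + product ⇌ idle adduct, settled at all times (K = 44.0 M⁻¹, ΔH = −28.0 kJ mol⁻¹)
    (constants at 35 °C)

In violet, with the other concentrations as charged, the substrate's half-life by its own step alone is 2.9 min, against 2.8 h for the intermediate by the partner step alone, the rate-limiting step. At 2.50 h violet holds 0% substrate and 59.2% intermediate. My constant gives violet an intermediate half-life of 3.28 h, between 2.8 h at 0.0482 h and 3.5 h at 2.50 h. For violet read at 10 h it gives 87.9%, and that flask stands at 84.2%. Teal's product has moved by 5 points once its partner stands at 0.604 equiv, the nearest such charge above its present one.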